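The easy step is to read the substrate as the fraction left, f, and not to count what is made. At 30.0 min Sunday's flask holds 80.5% and Saturday's 80.4%. These agree within the scatter of 1 percentage point, though one was loaded with 0.034 M and the other with 0.10 M. So I treat the loss as pseudo-first-order in substrate, and I count reagent by how long it has been in.

| flask | substrate | reagent | remark | time |
|---|---|---|---|---|
| Sunday's | 0.034 M | 0.035 M (in portions, 3) | run made earlier; portions every 15 min |  |
| Saturday's | 0.10 M | 0.035 M (in portions, 3) | run made earlier; portions every 15 min |  |
| elm | 0.050 M | 0.110 M (in portions, 3) | the portions of reagent follow each other after 15 min, the first at the start | 1.5 h |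
| alder | 0.050 M | 0.320 M (in portions, 3) | the portions of reagent follow each other after 15 min, the first at the start | 1.5 h |
| oak | 0.050 M | 0.0350 M (in portions, 3) | the portions of reagent follow each other after 15 min, the first at the start | 1.5 h |

| run | time / min | intermediate / % | substrate / % | side product / % | target / % |
|---|---|---|---|---|---|
| Sunday's | 4.00 | 0.7 | 100.0 | 0 | 0.8 |
| Sunday's | 12.0 | 2.8 | 95.1 | 0.6 | 0.2 |
| Sunday's | 20.0 | 4.3 | 88.8 | 0 | 2.7 |
| Sunday's | 30.0 | 7.2 | 80.5 | 2.0 | 5.6 |
| Saturday's | 8.00 | 2.1 | 96.2 | 0 | 0.9 |
| Saturday's | 15.0 | 4.0 | 91.9 | 1.4 | 0.1 |
| Saturday's | 25.0 | 5.6 | 82.5 | 0.2 | 3.4 |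
| Saturday's | 30.0 | 4.4 | 80.4 | 0.2 | 6.3 |

(each reading ± 1 percentage point)

- percentages count the substrate that a species holds: one homo dimer counts as two
- the earlier runs were read with a standard deviation of 1 percentage point
- what may be going on: substrate + reagent <-> intermediate; intermediate <-> target + by-product; 2 substrate -> homo dimer; substrate + by-product -> side product

- which of these there is most of at the end, counted by the substrate in it, elm (intermediate / side product / target / substrate)
- which of these there is most of at the end, counted by the substrate in it, alder (intermediate / side product / target / substrate)
- which of these there is most of at the end, counted by the substrate in it, oak (intermediate / side product / target / substrate)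
- the largest of these amounts at the end, in percent of the substrate charged, elm
- the largest of these amounts at the end, in percent of the substrate charged, alder
- the largest of these amounts at the end, in percent of the substrate charged, oak

Let c be the whole charge of reagent and τ the interval between portions. The exposure E is free reagent summed over time. Once the last portion is in, and if none is spent, a portion has on average stood for t − τ. My loss constant k is the fall of ln f per unit of exposure, read from the mean of the two readings at 30.0 min, when the exposure is c·τ:

k = −ln(f)/(c·τ) = 0.00691 L mol⁻¹ s⁻¹

f = exp(−k·c·(t − τ))

First, the main step alone in oak, with reagent never spent: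

f = 33.7%

The same line gives elm 3.28%.

Second, reagent is spent. In oak it is the limiting reagent. Each substrate lost now costs one reagent, so from the last portion on I carry the ratio of substrate to reagent, which starts from 0.0402 M over 0.0252 M:

ratio at the end = 2.32

f = 52.8%

The number rises.

Third, the rest. The readings miss 4.7 points on Sunday and 8.7 points on Saturday. Homo dimer and side product take substrate and spend no reagent, so the number comes down again. I commit to oak's substrate lying between my two lines.

The forecast says target at 62% (48% to 74%) for elm, target at 85% (70% to 93%) for alder, and substrate at 46% (37% to 55%) for oak. It starts from the same reading: “Substrate loss is about the same fraction in both runs despite threefold different loading”. My two lines for oak, 33.7% and 52.8%, stand on either side of its number.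

The flasks give target at 63.5% in elm, target at 83.2% in alder and substrate at 43.1% in oak.

    substrate + reagent ⇌ intermediate (K = 27.0 L mol⁻¹, k = 0.00600 L mol⁻¹ s⁻¹)
    intermediate ⇌ target + by-product (K = 0.970 M, k = 9.60 × 10⁻⁴ s⁻¹)
    2 substrate → homo dimer (k = 2.70 × 10⁻⁴ L mol⁻¹ s⁻¹)
    substrate + by-product → side product (k = 0.00930 L mol⁻¹ s⁻¹)

Oak's substrate lies between my lines, at 0.773 of the first line's exponent, with 48.9% of its reagent free at the end. Oak has not come to rest. Its substrate leads target, 30.8%, at 1.5 h, but the two tie at 1.22 times that time. After 15.0 h oak holds substrate 0.720%, target 50.9% and side product 38.7%.

Oak read at 40 min: the first line with k gives 69.6%. The flask holds 73.0%.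

(The runs come from a simulation with made-up constants, and the scatter is random.)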